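## The problem

Target 11 is a cyclohexene in which every ring carbon is functionalised; the ring is numbered C1 (OMe), C2 (OBz), C3=C4, C5–C6 (epoxide), and C7 is the CH2OBz carbon on C6. Four contiguous stereocentres must be set: C1 and C2 are trans, the epoxide oxygen lies on the face of the C1 methoxy group, and the quaternary C6 carries C7 trans to that methoxy group. C1 and C2 can be made as a pair, but afterwards they are the only handles on the epoxide face, and because they sit on opposite faces of the ring their control over C5/C6 is a difference of two biases. The vinyl epoxide (C3=C4 next to the C5–C6 oxirane) tolerates neither acid nor nucleophiles that add in the SN2' sense, the two benzoates do not survive hydride or alkoxide, and the allylic C2 benzoate can ionise. Any cyclohexadiene intermediate that keeps the C1 and C2 oxygens is a dihydroarene and can aromatise by loss of methanol or benzoic acid. The enabling feature is that the trans-dioxygenated C1–C2 unit lies between C6, which bears the carboxyl-level carbon C7, and C3, while C3–C4–C5–C6 has the oxidation level of a 1,3-diene plus O2. The carbocycle is therefore the adduct of an (E)-1,2-dioxyethene across C3 and C6 of a 3-carboxy-2-pyrone, after loss of CO2.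

## Retrosynthesis

**11 to 10.** The C5–O bond of the epoxide is cut and one oxygen is added back, giving the bicyclic endoperoxide 10, whose O–O bridge spans C3 and C6. Direct epoxidation of a diene would have to choose between two double bonds and would favour the face anti to the allylic C1 methoxy group. The endoperoxide ties both oxygens to one face in a single event and leaves only the choice of which oxygen is removed. The forward reaction needs a phosphine to attack the less hindered oxygen on C3, so that the C6 alkoxide closes onto C5.

**10 to 9.** The C3–O and C6–O bonds are cut, giving diene dibenzoate 9 and O2. Two stereocentres are removed and 9 keeps only C1 and C2. The forward [4+2] addition of singlet oxygen must occur on the face of the C1 methoxy group, anti to the C2 benzoate.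

**9 to 8 to 7.** The two benzoate C–O bonds are cut (diol 8), then C7 is taken back to the ester level (diene ester 7). No hydride distinguishes a conjugated methyl ester from a benzoate reliably, so reducing both and benzoylating both costs no extra step compared with any selective scheme. The forward steps must avoid acid, because 7, 8 and 9 are all dihydroarenes.

**7 to 6.** CO2 is added back across C3 and C6, giving the 2-oxabicyclo[2.2.2]octenone 6. This turns the sensitive diene into a stable, isolable bicycle. Both bridgeheads become sp2 in the forward cycloreversion, so only the C1/C2 configuration of 6 is passed on.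

**6 to 5 + 4 (key disconnection).** The C1–C6 and C2–C3 bonds are cut, giving commercial methyl 2-oxo-2H-pyran-3-carboxylate 5 and (E)-2-methoxyvinyl benzoate 4. Cutting C1–C2 or C5–C6 instead would give open chains in which the trans-diol and the quaternary centre would each need separate control. This cut makes the ring, both skeletal bonds and the C1/C2 pair in one catalytic step from two achiral pieces. The forward step must be regioselective, must keep the E geometry, and must use one face of the dienophile.

**4 to 2 + 3, and 2 to 1.** The enol ester C–O bond is cut, giving methoxyacetaldehyde 2 and benzoyl chloride 3. Aldehyde 2 comes from its commercial dimethyl acetal 1. The benzoate is chosen as the weaker donor, so that the methoxy group alone polarises the alkene. It also makes 4 non-volatile and UV-active, which eases the separation of the E isomer.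

## Roads not taken

Alternative 1: Payne migration of a spiro epoxide into the ring.
- Cut: the C5–O bond of the ring epoxide is cut and the oxygen is reassigned to C7. The precursor is the spiro-epoxy alcohol A2, with the C6–C7 oxirane trans to a free C5 hydroxyl.
- Forward key step: NaH converts the C5 hydroxyl to its alkoxide, which opens the spiro epoxide at C6 with inversion. This gives the ring-fused epoxy primary alcohol A1.
- Merits: the epoxide face is fixed stereospecifically by the C5 carbinol. The C7 hydroxyl is freed exactly where a benzoate is needed. The equilibrium should favour the more substituted epoxide and the primary alkoxide.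
- Weak points: the attack is at a fully substituted carbon. The product alkoxide sits next to a vinyl epoxide under basic conditions. A2 already contains four stereocentres on a cyclohexene, so the ring construction and the face of the spiro epoxidation are left unsolved. The silyl-to-benzoate exchange adds two steps.
- Comparison: in certainty of the epoxide configuration this road is better than the chosen plan, which relies on a substrate-controlled oxygen addition. The chosen plan offers in return an eight-step sequence that builds the ring and the C1/C2 pair catalytically.

Alternative 2: samarium pinacol closure creating the C1–C6 cis-diol.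
- Cut: the C1–C6 bond is cut. The precursor is the (Z)-keto-aldehyde A4 (C1 aldehyde, C6 ketone, silyl and p-methoxybenzyl ethers on C2, C5 and C7).
- Forward key step: SmI2 (divalent samarium) couples the two carbonyl groups and gives the cyclohexene cis-diol A3.
- Merits: ring closure and two stereocentres arise in one step with dependable cis selectivity through a samarium-bridged diketyl. All oxygens are differentiated. No cyclohexadiene is involved. The epoxide would later be closed by SN2 displacement at C5, so its face is certain.
- Weak points: both carbonyl groups of A4 carry α-alkoxy groups, and reductive cleavage of such groups by SmI2 competes with coupling. The Z-γ-oxygenated enone can isomerise. After the key step at least six further operations are needed, including selective O-methylation at C1 next to a tertiary C6 hydroxyl and activation of an allylic C5 alcohol. A4 itself needs a long acyclic sequence.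
- Comparison: this road is better in oxygen differentiation and in epoxide control. The chosen plan is roughly half as long and uses no protecting groups.

Alternative 3: chromium-mediated alkenyl addition closing C2–C3.
- Cut: the C2–C3 bond is cut. The precursor is the epoxy aldehyde A6, which carries a (Z)-alkenyl iodide at C3/C4.
- Forward key step: CrCl2 with catalytic NiCl2 generates an alkenylchromium species that adds to the C2 aldehyde and gives the allylic alcohol A5. One benzoylation then gives the target.
- Merits: the closure is mild and chemoselective and tolerates the epoxide and the ester. The epoxide centres can be set in the open chain by a reagent-controlled Sharpless epoxidation. A wrong C2 epimer could be corrected by Mitsunobu inversion with benzoic acid.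
- Weak points: the C2 configuration arises under substrate control from an α-methoxy aldehyde that can epimerise at C1. A6 holds three stereocentres and a Z-iodoalkene on an epoxide, so the linear sequence is long. Chromium is used in excess.
- Comparison: epoxide control and endgame brevity are better here. The chosen plan has a far shorter overall sequence and makes C1/C2 in one catalytic step.

Key step: step 3

Assumption: the absolute sense of the Cu(OSO2CF3)2–bis(oxazoline) catalyst is taken from the distorted square-planar chelate model. If the (S,S) ligand gives the antipodal series, the equally available (R,R) ligand is used with nothing else changed.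

## Route

Step 1
Reactants: 1 methoxyacetaldehyde dimethyl acetal (1,1,2-trimethoxyethane)
Product: 2 methoxyacetaldehyde
Conditions: 1 M aq. HCl, 50 °C; NaCl saturation, continuous CH2Cl2 extraction, MgSO4; used as a dried CH2Cl2 solution after removal of methanol
Reagents that add atoms: water, O
Why: Acid-catalysed acetal hydrolysis; the small, water-soluble aldehyde is carried on in solution to avoid self-condensation.

Step 2
Reactants: 2 methoxyacetaldehyde; 3 benzoyl chloride
Product: 4 (E)-2-methoxyvinyl benzoate
Conditions: Et3N (2 equiv), DMAP (cat.), CH2Cl2, 0 °C to rt; chromatography on Et3N-deactivated silica to separate the E from the Z isomer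
Reagents that add atoms: none
Why: Enol ester formation by O-acylation of the amine-generated enolate of an α-alkoxy aldehyde; both geometric isomers are expected, and the E isomer should be recognisable by its larger vicinal alkene coupling.

Step 3
Reactants: 5 methyl 2-oxo-2H-pyran-3-carboxylate; 4 (E)-2-methoxyvinyl benzoate
Product: 6 methyl (1R,4S,7R,8R)-7-(benzoyloxy)-8-methoxy-3-oxo-2-oxabicyclo[2.2.2]oct-5-ene-4-carboxylate (methoxy syn to the C5=C6 bridge, benzoate syn to the lactone bridge)
Conditions: Cu(OSO2CF3)2 (10 mol%), 2,2'-(propane-2,2-diyl)bis[(4S)-4-tert-butyl-4,5-dihydrooxazole] (11 mol%), 4 Å MS, CH2Cl2, −20 °C to 0 °C, slow addition of 4 (1.5 equiv)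
Reagents that add atoms: none
Why: The copper salt binds the lactone and ester carbonyls of 5 as a six-membered chelate and lowers the pyrone LUMO, and 4, polarised by the methoxy donor so that the benzoate-bearing carbon is its nucleophilic terminus, adds in a concerted but asynchronous inverse-electron-demand Diels–Alder reaction; the closest known reaction type is the chiral Lewis acid-catalysed (bis(oxazoline)–copper type) cycloaddition of 3-carboalkoxy-2-pyrones with electron-rich alkenes such as enol ethers. The six-membered carbocycle closes by intermolecular suprafacial [4+2] addition across pyrone C3 and C6, which also creates the 2-oxabicyclo[2.2.2]octene bridge. Regiochemistry follows from pairing the nucleophilic benzoate-bearing carbon with the electrophilic pyrone C6 and the incipient oxocarbenium carbon with the enolate-like C3. C7 and C8 of 6 are trans because the E geometry of 4 is carried over suprafacially. The bridgeheads C1 and C4 are fixed by the pyrone face that the tert-butyl group of the ligand leaves open in the distorted square-planar chelate. The absolute configuration at C7/C8 follows from that face together with the endo placement of the methoxy group (under pyrone C4–C5, hence anti to the lactone bridge in 6), the usual preference of the alkoxy donor in this reaction class. The step therefore needs regio-, endo- and face selectivity and retention of the alkene geometry; bidentate chelation, the push–pull polarisation of 4 and low temperature, which keeps bond formation concerted and suppresses benzoate participation in an oxocarbenium intermediate, are what secure them.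

Step 4
Reactants: 6 methyl (1R,4S,7R,8R)-7-(benzoyloxy)-8-methoxy-3-oxo-2-oxabicyclo[2.2.2]oct-5-ene-4-carboxylate
Product: 7 methyl (5R,6R)-5-(benzoyloxy)-6-methoxycyclohexa-1,3-diene-1-carboxylate
Conditions: PhMe, 100 °C, solid NaHCO3, BHT (cat.), argon
Reagents that add atoms: none
Why: Thermal retro-[4+2] loss of CO2 from a bridged pyrone adduct, helped by conjugation of the new diene with the ester; both bridgeheads become sp2 and the two oxygenated centres are untouched, with the buffer suppressing acid-catalysed aromatisation.

Step 5
Reactants: 7 methyl (5R,6R)-5-(benzoyloxy)-6-methoxycyclohexa-1,3-diene-1-carboxylate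
Product: 8 (1R,6R)-5-(hydroxymethyl)-6-methoxycyclohexa-2,4-dien-1-ol
Conditions: i-Bu2AlH (6 equiv), CH2Cl2, −78 °C; aq. potassium sodium tartrate (KNaC4H4O6) work-up
Reagents that add atoms: none
Why: 1,2-Reduction of the conjugated ester to the allylic alcohol with simultaneous reductive cleavage of the benzoate; the neutral tartrate work-up avoids acid-induced aromatisation of the dienediol.

Step 6
Reactants: 8 (1R,6R)-5-(hydroxymethyl)-6-methoxycyclohexa-2,4-dien-1-ol; 3 benzoyl chloride
Product: 9 [(5R,6R)-5-(benzoyloxy)-6-methoxycyclohexa-1,3-dien-1-yl]methyl benzoate
Conditions: BzCl (2.4 equiv in all), pyridine, DMAP (cat.), CH2Cl2, 0 °C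
Reagents that add atoms: benzoyl chloride (the second equivalent of 3), O=C(Cl)c1ccccc1
Why: Standard acylation of the primary and the secondary allylic hydroxyl, each taking one benzoyl group from one molecule of 3; no stereocentre is affected.

Step 7
Reactants: 9 [(5R,6R)-5-(benzoyloxy)-6-methoxycyclohexa-1,3-dien-1-yl]methyl benzoate
Product: 10 [(1S,4S,7S,8S)-8-(benzoyloxy)-7-methoxy-2,3-dioxabicyclo[2.2.2]oct-5-en-1-yl]methyl benzoate (peroxide bridge syn to the methoxy group)
Conditions: O2, visible light, tetraphenylporphyrin (cat.), CH2Cl2, −20 °C; chromatographic removal of the minor face isomer
Reagents that add atoms: oxygen, O=O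
Why: Singlet-oxygen [4+2] cycloaddition to a cyclohexa-1,3-diene, which places both oxygens on one face; with the two allylic substituents pseudoaxial on opposite faces, attack is expected past the small methoxy group and away from the bulkier benzoate.

Step 8
Reactants: 10 [(1S,4S,7S,8S)-8-(benzoyloxy)-7-methoxy-2,3-dioxabicyclo[2.2.2]oct-5-en-1-yl]methyl benzoate
Product: 11 [(1R,2S,3R,6R)-3-(benzoyloxy)-2-methoxy-7-oxabicyclo[4.1.0]hept-4-en-1-yl]methyl benzoate
Conditions: PPh3 (1.05 equiv), CH2Cl2, 0 °C to rt
Reagents that add atoms: none
Why: Phosphine deoxygenation of an unsaturated bicyclic endoperoxide to a vinyl epoxide: PPh3 should attack the less hindered peroxide oxygen on the secondary carbon, and the tertiary alkoxide then closes on the neighbouring alkene carbon in a syn SN2' displacement of Ph3P=O, so the epoxide keeps the face of the peroxide bridge and the double bond moves to C3=C4.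

## Compound list

1 | methoxyacetaldehyde dimethyl acetal (1,1,2-trimethoxyethane) | COCC(OC)OC | starting material
2 | methoxyacetaldehyde | COCC=O | intermediate
3 | benzoyl chloride | O=C(Cl)c1ccccc1 | starting material
4 | (E)-2-methoxyvinyl benzoate | CO/C=C/OC(=O)c1ccccc1 | intermediate
5 | methyl 2-oxo-2H-pyran-3-carboxylate | COC(=O)C1=CC=COC1=O | starting material
6 | methyl (1R,4S,7R,8R)-7-(benzoyloxy)-8-methoxy-3-oxo-2-oxabicyclo[2.2.2]oct-5-ene-4-carboxylate | CO[C@H]1[C@H](OC(=O)c2ccccc2)[C@H]2C=C[C@]1(C(=O)OC)C(=O)O2 | intermediate
7 | methyl (5R,6R)-5-(benzoyloxy)-6-methoxycyclohexa-1,3-diene-1-carboxylate | CO[C@H]1[C@H](OC(=O)c2ccccc2)C=CC=C1C(=O)OC | intermediate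
8 | (1R,6R)-5-(hydroxymethyl)-6-methoxycyclohexa-2,4-dien-1-ol | CO[C@H]1[C@H](O)C=CC=C1CO | intermediate
9 | [(5R,6R)-5-(benzoyloxy)-6-methoxycyclohexa-1,3-dien-1-yl]methyl benzoate | CO[C@H]1[C@H](OC(=O)c2ccccc2)C=CC=C1COC(=O)c1ccccc1 | intermediate
10 | [(1S,4S,7S,8S)-8-(benzoyloxy)-7-methoxy-2,3-dioxabicyclo[2.2.2]oct-5-en-1-yl]methyl benzoate | CO[C@H]1[C@H](OC(=O)c2ccccc2)[C@@H]2C=C[C@@]1(COC(=O)c1ccccc1)OO2 | intermediate
11 | [(1R,2S,3R,6R)-3-(benzoyloxy)-2-methoxy-7-oxabicyclo[4.1.0]hept-4-en-1-yl]methyl benzoate | CO[C@H]1[C@H](OC(=O)c2ccccc2)C=C[C@H]2O[C@]21COC(=O)c1ccccc1 | target

## Step count and risks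

Total steps: 8. Longest linear sequence: 8 (1 to 11); 3 and 5 enter as commercial materials.

**Step 3 (key step).** What may go wrong: incomplete discrimination between the endo and exo orientations of the dienophile, or incomplete face shielding by the ligand. The endo and exo adducts from one pyrone face give enantiomeric dienes after CO2 loss, so either leak lowers the enantiopurity of 7. A second danger is stepwise bond formation through an oxocarbenium zwitterion, where bond rotation or benzoate participation would erode the trans relationship. The fallback sets out from 2 and 5 and returns at 8; it replaces catalyst control by a covalent auxiliary on the dienophile. Aldehyde 2 is acylated with (1R,2S,5R)-menthyl chloroformate (Et3N, DMAP) to give (E)-2-methoxyvinyl (1R,2S,5R)-menthyl carbonate F1 after separation from its Z isomer. Cycloaddition of F1 with 5 under ZnBr2 in CH2Cl2 should give diastereomeric adducts, of which the two with the required configuration at the oxygenated carbons are the endo-methoxy adduct F2 and the exo-methoxy adduct F3. They are separated from the others by chromatography or crystallisation and pooled, and both lose CO2 under the conditions of step 4 to give the same diene carbonate F4. The i-Bu2AlH reduction of step 5 removes the carbonate together with the ester and delivers 8.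

**Step 7.** What may go wrong: poor facial selectivity of the oxygen addition. The methoxy and benzoate groups screen opposite faces and the preference rests only on their size difference, so much material may go to the wrong face. The fallback sets out from 8 and returns at 11; it uses a reagent-controlled, hydroxyl-directed epoxidation in place of the cycloaddition. Diol 8 is treated with Ti(OCH(CH3)2)4, D-(−)-diethyl tartrate and t-BuOOH (4 Å MS, CH2Cl2, −20 °C). This Sharpless epoxidation is directed by the primary allylic hydroxyl to the C5=C6 double bond. The tartrate is chosen by the empirical face rule: referred to the sense in which L-(+)-diethyl tartrate converts (E)-hex-2-en-1-ol into its (2S,3S)-epoxy alcohol, the face cis to the methoxy group of 8 is the one served by the D-(−) ester. The product is (1R,2S,3R,6R)-1-(hydroxymethyl)-2-methoxy-7-oxabicyclo[4.1.0]hept-4-en-3-ol F5, and dibenzoylation of F5 with 3 (pyridine, DMAP, 0 °C) gives 11. Because this path also bypasses step 8, it covers a regiochemical leak in the phosphine step, should PPh3 attack the peroxide oxygen on the tertiary carbon.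

**Step 2.** What may go wrong: preferential formation of the Z enol ester. Cis-1,2-dioxygenated alkenes and chelated enolates are favoured, so the E isomer may be the minor component and the supply of 4 limited. The fallback sets out from 2 and returns at 4; it relies on geometric isomerisation instead of direct formation. The co-formed (Z)-2-methoxyvinyl benzoate F6 is isolated and irradiated with a triplet sensitiser (benzophenone, benzene, 350 nm) to a photostationary mixture. The E isomer 4 is harvested by chromatography, and F6 is recycled.

**Step 4.** What may go wrong: aromatisation of the dihydroarene-type diene by loss of benzoic acid or methanol at the temperature needed for cycloreversion, autocatalysed by the acid released. The fallback sets out from 6 and returns at 7; it is a stepwise, low-temperature equivalent of the CO2 extrusion. The strained, doubly activated bridged lactone of 6 is opened selectively (LiOH, 1 equiv, THF–H2O, 0 °C) to (1R,4R,5R,6R)-5-(benzoyloxy)-4-hydroxy-6-methoxy-1-(methoxycarbonyl)cyclohex-2-ene-1-carboxylic acid F7, which keeps the configuration of 6. Dehydrative decarboxylation of F7 (PPh3, diisopropyl azodicarboxylate, THF, 0 °C) removes CO2 and the activated hydroxyl in a syn-1,4 elimination across the ring double bond and should give 7 without heating.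

## Further compounds

F1 | step 3 | (E)-2-methoxyvinyl (1R,2S,5R)-menthyl carbonate | CO/C=C/OC(=O)O[C@@H]1C[C@H](C)CC[C@H]1C(C)C
F2 | step 3 | endo-methoxy cycloadduct, menthyl carbonate analogue of 6 | CO[C@H]1[C@H](OC(=O)O[C@@H]3C[C@H](C)CC[C@H]3C(C)C)[C@H]2C=C[C@]1(C(=O)OC)C(=O)O2
F3 | step 3 | exo-methoxy cycloadduct, same configuration at the oxygenated carbons as F2, both bridgeheads inverted | CO[C@H]1[C@H](OC(=O)O[C@@H]3C[C@H](C)CC[C@H]3C(C)C)[C@@H]2C=C[C@@]1(C(=O)OC)C(=O)O2
F4 | step 3 | methyl (5R,6R)-6-methoxy-5-{[(1R,2S,5R)-menthyloxy]carbonyloxy}cyclohexa-1,3-diene-1-carboxylate | CO[C@H]1[C@H](OC(=O)O[C@@H]2C[C@H](C)CC[C@H]2C(C)C)C=CC=C1C(=O)OC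
F5 | step 7 | (1R,2S,3R,6R)-1-(hydroxymethyl)-2-methoxy-7-oxabicyclo[4.1.0]hept-4-en-3-ol | CO[C@H]1[C@H](O)C=C[C@H]2O[C@]21CO
F6 | step 2 | (Z)-2-methoxyvinyl benzoate | CO/C=C\OC(=O)c1ccccc1
F7 | step 4 | (1R,4R,5R,6R)-5-(benzoyloxy)-4-hydroxy-6-methoxy-1-(methoxycarbonyl)cyclohex-2-ene-1-carboxylic acid (configuration of 6) | CO[C@H]1[C@H](OC(=O)c2ccccc2)[C@H](O)C=C[C@]1(C(=O)OC)C(=O)O
A1 | alternative 1 | ring-fused epoxy primary alcohol (C2 tert-butyldimethylsilyl ether) | CO[C@H]1[C@H](O[Si](C)(C)C(C)(C)C)C=C[C@H]2O[C@]21CO
A2 | alternative 1 | spiro-epoxy alcohol with the C6–C7 oxirane trans to the C5 hydroxyl | CO[C@H]1[C@H](O[Si](C)(C)C(C)(C)C)C=C[C@@H](O)[C@@]12CO2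
A3 | alternative 2 | cyclohexene cis-1,2-diol | O[C@H]1[C@H](O[Si](C)(C)C(C)(C)C)C=C[C@H](OCc2ccc(OC)cc2)[C@]1(O)CO[Si](c3ccccc3)(c4ccccc4)C(C)(C)C
A4 | alternative 2 | (Z)-keto-aldehyde precursor | O=C[C@H](O[Si](C)(C)C(C)(C)C)/C=C\[C@H](OCc1ccc(OC)cc1)C(=O)CO[Si](c1ccccc1)(c1ccccc1)C(C)(C)C
A5 | alternative 3 | C2 allylic alcohol of the target skeleton | CO[C@H]1[C@H](O)C=C[C@H]2O[C@]21COC(=O)c1ccccc1
A6 | alternative 3 | epoxy aldehyde carrying the (Z)-alkenyl iodide | O=C[C@H](OC)[C@]1(COC(=O)c2ccccc2)O[C@@H]1/C=C\I
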